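Decide first what you will carry out of these runs: I carry one ratio read straight off the readings, and no fitted constant.

| flask | left-handed substrate | right-handed substrate | reagent | free catalyst | racemization catalyst | remark | time |
|---|---|---|---|---|---|---|---|
| north-west | 9.5 mM | 9.5 mM | 2.2 equiv | 5 mol% | 3.6 mol% | run made earlier |  |
| south | 14 mM | 14 mM | 2.2 equiv | 5 mol% | 3.6 mol% | run made earlier |  |
| south-west | 19 mM | 19 mM | 4.4 equiv | 5 mol% | 3.6 mol% | run made earlier |  |
| flask | 19 mM | 19 mM | 2.20 equiv | 5 mol% | 3.6 mol% |  | 30 min |

| run | time / min | left-handed product / % | right-handed product / % |
|---|---|---|---|
| north-west | 2.00 | 0.2 | 0 |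
| north-west | 4.00 | 0.3 | 0.4 |
| north-west | 6.00 | 0.3 | 0.1 |
| north-west | 12.0 | 0.7 | 0.4 |
| north-west | 25.0 | 1.3 | 0.7 |
| south | 2.00 | 0.5 | 0.5 |
| south | 6.00 | 0.1 | 0.3 |
| south | 12.0 | 1.1 | 0.8 |
| south | 15.0 | 1.5 | 0.9 |
| south | 25.0 | 2.0 | 1.6 |
| south-west | 2.00 | 1.0 | 0.7 |
| south-west | 6.00 | 2.6 | 0.9 |
| south-west | 12.0 | 4.6 | 2.6 |
| south-west | 15.0 | 4.7 | 2.9 |
| south-west | 25.0 | 7.3 | 4.0 |

(readings scatter by 0.3 percentage points)
- free catalyst is single-handed; left-handed substrate and right-handed substrate are mirror images of each other, charged as a racemate, each of them at the stated concentration
- the numbers in the tables scatter with a standard deviation of 0.3 percentage points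
- an excess is the difference of the two amounts in percent of their sum
- an excess is below zero if the other one leads
* excess of left-handed product over right-handed product in the product at 1.5 min
* excess of left-handed product over right-handed product in the product at 30 min
* part of the left-handed substrate and right-handed substrate charged together that has reacted at 30 min

A single reading scatters by 0.3 percentage points, so I sum each product over all the south-west readings, and left-handed over right-handed gives 1.82. Call this s, the selectivity factor, the ratio of the two product rates while [left-handed substrate] equals [right-handed substrate]. It means a product excess (s−1)/(s+1) of 29.1%.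

Now turn the settings. A larger charge at fixed equivalents and loadings should, reckoned by hand, speed the flask and leave s alone, and the pace does rise, from 2.00% reacted at 25.0 min in the north-west run to 3.60% in the south run. Twice the reagent should likewise raise the pace in proportion, but that is my assumption, since the south-west run differs from the south run in charge as well as in equivalents. Your flask is the south-west recipe with half its reagent, so I take half of that run's 11.3% and stretch it in proportion to time, which gives an estimate of 6.78% reacted at 30 min. The three runs all have 5 mol% of free catalyst and 3.6 mol% of racemization catalyst, so their readings say nothing on a change of either loading.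

So solve the excess at both ends. At 1.5 min the substrates are nearly equal, which gives 29.1%. At 30 min, with the racemization catalyst idle, the rate ratio s·[left-handed substrate]/[right-handed substrate] falls to 1.74, an excess of 27.1% in the fresh product, and the accumulated product sits about midway, at 28.1%. With the substrates held equal it stays at 29.1%, and I commit to that span.

The forecast gives 27% at 1.5 min, 26% at 30 min and 6.5% reacted, reasoning that “At such low conversion, with racemization present, it should stay nearly constant”, and its excesses lie below mine.

The flask gives 29.0% at 1.5 min, 28.2% at 30 min, and 6.89% reacted.

    reagent + free catalyst + left-handed substrate → free catalyst + left-handed product (k = 200 M⁻² min⁻¹)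
    reagent + free catalyst + right-handed substrate → free catalyst + right-handed product (k = 110 M⁻² min⁻¹)
    left-handed substrate + racemization catalyst ⇌ right-handed substrate + racemization catalyst, rate k3*[racemization catalyst]*[left-handed substrate] forward; the back reaction follows from the equilibrium constant (k = 14.0 M⁻¹ min⁻¹)
    free catalyst → spent catalyst (k = 0.0440 min⁻¹)
    2 free catalyst ⇌ resting dimer, settled at all times (K = 1000 M⁻¹)

In this flask at 12.5 min, the reaction to left-handed product used left-handed substrate at 0.33 of the rate of the forward racemization step alone, which is less than that step, and at 30 min right-handed substrate leads by 1.54%. Put into s, that lead gives 1.76, a fresh excess of 27.7%, and the flask's 28.2% lies between that and 29.1%.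

For the neighbour with 12 mol% of free catalyst, s gives 29.1% at the start, and with 85% of the left-handed and 90% of the right-handed substrate left, a fresh excess of 26.4% at 30 min. That neighbour computes to 28.9% at 1.5 min and to 27.6% at 30 min, which is more than that fresh excess, with 12.3% reacted.

(The data were generated by integration from invented constants, noise included.)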